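## Retrosynthetic overview

1. The target is reached last by hydrogenolysis of a benzyl ether on the ring A phenol.
2. The C2–C3 bond and the only stereocenter (C2, S) come from an enantioselective hydroxymethylation of an α-aryloxy ketone with formaldehyde under chiral quaternary ammonium ion-pair catalysis (metal-free).
3. The C2–O(aryl) bond comes from Williamson etherification of an α-bromoketone with dihydroconiferyl alcohol (ring B, used with its alkanol free).
4. The α-bromoketone comes from O-benzylated acetosyringone (ring A).
5. No ring is formed; both benzene rings are bought intact.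

Assumption: the stereocenter in the SMILES is (S) (priorities OAr > C=O > CH2OH > H). The sense of induction in step 4 is assigned by analogy with cinchonidinium-mediated enolate alkylations and must be confirmed on the first batch; if it is reversed, the pseudoenantiomeric cinchoninium salt is used in the same step.

## Route

Step 1
Reactants: 1 acetosyringone, 1-(4-hydroxy-3,5-dimethoxyphenyl)ethan-1-one
Product: 2 1-[4-(benzyloxy)-3,5-dimethoxyphenyl]ethan-1-one
Conditions: BnBr (1.2 equiv), K2CO3 (2 equiv), DMF, 60 °C, 4 h
Reagents that add atoms: benzyl bromide, BrCc1ccccc1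
Why: Williamson O-benzylation of the acidic phenol (pKa about 8) is clean with K2CO3, and the ether masks a phenoxide that would otherwise self-alkylate in step 3 and shut down ketone enolisation in step 4.

Step 2
Reactants: 2 1-[4-(benzyloxy)-3,5-dimethoxyphenyl]ethan-1-one
Product: 3 2-bromo-1-[4-(benzyloxy)-3,5-dimethoxyphenyl]ethan-1-one
Conditions: CuBr2 (2.1 equiv), EtOAc/CHCl3 1:1, reflux, 3 h
Reagents that add atoms: CuBr2 (copper dibromide), [Cu+2].[Br-].[Br-]
Why: Heterogeneous CuBr2 α-bromination of an aryl methyl ketone through its enol stops at the monobromide and is standard for alkoxy-substituted acetophenones; the ring positions flanked by the acyl group and the benzyl ether are left alone.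

Step 3
Reactants: 3 2-bromo-1-[4-(benzyloxy)-3,5-dimethoxyphenyl]ethan-1-one; 4 dihydroconiferyl alcohol, 4-(3-hydroxypropyl)-2-methoxyphenol (1.05 equiv)
Product: 5 1-[4-(benzyloxy)-3,5-dimethoxyphenyl]-2-[4-(3-hydroxypropyl)-2-methoxyphenoxy]ethan-1-one
Conditions: K2CO3 (1.5 equiv), acetone, rt, 12 h
Reagents that add atoms: none
Why: Williamson ether synthesis (SN2 on an activated α-keto bromide); K2CO3 ionises only the phenol (pKa about 10) and not the alkanol (pKa about 16), so O-arylation is chemoselective without protecting the side-chain alcohol.

Step 4
Reactants: 5 1-[4-(benzyloxy)-3,5-dimethoxyphenyl]-2-[4-(3-hydroxypropyl)-2-methoxyphenoxy]ethan-1-one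
Product: 6 (S)-1-[4-(benzyloxy)-3,5-dimethoxyphenyl]-3-hydroxy-2-[4-(3-hydroxypropyl)-2-methoxyphenoxy]propan-1-one
Conditions: (CH2O)n (2.0 equiv CH2O), O-allyl-N-(9-anthracenylmethyl)cinchonidinium bromide (10 mol %), Cs2CO3 (20 mol %), toluene/CH2Cl2 2:1, −20 °C, 24–36 h; pH 7 phosphate buffer quench at −20 °C
Reagents that add atoms: formaldehyde (released from paraformaldehyde), C=O
Why: Proposed new method: enantioselective hydroxymethylation of an α-aryloxy aryl ketone by chiral ammonium ion-pair (solid–liquid phase-transfer) catalysis, forming the C2–C3 bond and setting C2; Cs2CO3 deprotonates 5 at the solid surface (α-aryloxyacetophenones have pKa about 21 in DMSO, and this is the same enolate that K2CO3/formaldehyde engages in the racemic reaction), the (Z)-enolate of 5 enters the apolar phase as a contact ion pair with the cinchonidinium cation, whose anthracenyl and quinoline walls leave only the Si face of the α-carbon open to monomeric formaldehyde, so C–C bond formation gives the (S)-aldolate, which is protonated by 5 or CsHCO3 so that the base turns over; the new tertiary α-C–H is not re-enolised at −20 °C because the tetrasubstituted enolate it would give suffers allylic 1,3-strain (about 2 pKa units less acidic), so racemisation, E1cB loss of water and a second hydroxymethylation are slow, and formaldehyde addition is exergonic enough to hold back retro-aldol; the closest known reaction types are cinchonidinium phase-transfer alkylation of α-alkoxy aryl ketones (whose tertiary α-alkoxy ketone products keep their ee under hydroxide), phase-transfer direct aldol reactions of glycine imines, and the racemic K2CO3/formaldehyde hydroxymethylation used on this substrate class.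

Step 5
Reactants: 6 (S)-1-[4-(benzyloxy)-3,5-dimethoxyphenyl]-3-hydroxy-2-[4-(3-hydroxypropyl)-2-methoxyphenoxy]propan-1-one
Product: 7 (S)-3-hydroxy-1-(4-hydroxy-3,5-dimethoxyphenyl)-2-[4-(3-hydroxypropyl)-2-methoxyphenoxy]propan-1-one (target)
Conditions: H2 (1 atm), 10% Pd/C, EtOAc, rt, 1–2 h (stopped at full conversion); filter, concentrate below 30 °C
Reagents that add atoms: none
Why: Catalytic hydrogenolysis of the hindered benzyl aryl ether is fast under neutral aprotic conditions, while the electron-rich para-oxygenated aryl ketone and the α-aryloxy C–O bond are slow to reduce at 1 atm and rt; with no acid or base present, C2 is not epimerised.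

## Compound list

1 | acetosyringone, 1-(4-hydroxy-3,5-dimethoxyphenyl)ethan-1-one | CC(=O)c1cc(OC)c(O)c(OC)c1 | starting material
2 | 1-[4-(benzyloxy)-3,5-dimethoxyphenyl]ethan-1-one | CC(=O)c1cc(OC)c(OCc2ccccc2)c(OC)c1 | intermediate
3 | 2-bromo-1-[4-(benzyloxy)-3,5-dimethoxyphenyl]ethan-1-one | BrCC(=O)c1cc(OC)c(OCc2ccccc2)c(OC)c1 | intermediate
4 | dihydroconiferyl alcohol, 4-(3-hydroxypropyl)-2-methoxyphenol | COc1cc(CCCO)ccc1O | starting material
5 | 1-[4-(benzyloxy)-3,5-dimethoxyphenyl]-2-[4-(3-hydroxypropyl)-2-methoxyphenoxy]ethan-1-one | COc1cc(CCCO)ccc1OCC(=O)c1cc(OC)c(OCc2ccccc2)c(OC)c1 | intermediate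
6 | (S)-1-[4-(benzyloxy)-3,5-dimethoxyphenyl]-3-hydroxy-2-[4-(3-hydroxypropyl)-2-methoxyphenoxy]propan-1-one | COc1cc(CCCO)ccc1O[C@@H](CO)C(=O)c1cc(OC)c(OCc2ccccc2)c(OC)c1 | intermediate
7 | (S)-3-hydroxy-1-(4-hydroxy-3,5-dimethoxyphenyl)-2-[4-(3-hydroxypropyl)-2-methoxyphenoxy]propan-1-one | COc1cc(CCCO)ccc1O[C@@H](CO)C(=O)c1cc(OC)c(O)c(OC)c1 | target

## Step count and risks

Total step count: 5. Longest linear sequence: 5 steps (1 → 2 → 3 → 5 → 6 → 7); compound 4 is bought and used as such.

Steps most likely to fail:

Step 4 (the proposed new reaction). The risks are low enantioselectivity with so small an electrophile, slow release of formaldehyde from paraformaldehyde at −20 °C, erosion of ee by re-enolisation or retro-aldol, E1cB dehydration to the α-aryloxy enone, and double hydroxymethylation. The ee of 6 is measured by chiral HPLC before going on. The fallback uses known chemistry and moves the C–C bond formation from a basic ion-pair aldol to a Lewis-acid Mukaiyama aldol on a preformed silicon enolate. It sets out from 5. Soft enolisation and silylation with TMSOTf (2.5 equiv) and Et3N (3 equiv) in CH2Cl2 at 0 °C give the bis-silylated compound (Z)-1-[4-(benzyloxy)-3,5-dimethoxyphenyl]-2-{2-methoxy-4-[3-(trimethylsilyloxy)propyl]phenoxy}-1-(trimethylsilyloxy)ethene F1. F1 is submitted to the catalytic asymmetric aqueous hydroxymethylation of silicon enolates: Sc(OTf)3 (10 mol %), enantiopure 6,6'-bis(1-hydroxy-2,2-dimethylpropyl)-2,2'-bipyridine (12 mol %, the antipode that gives the S product), 37% aqueous formaldehyde (5 equiv), DME/H2O 9:1, −20 °C. A dilute citric acid/MeOH work-up frees the side-chain alcohol, and the sequence comes back to the route at 6. The medium is not basic, so the product is not enolised.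

Step 5. The risks are over-reduction of the aryl ketone to the benzylic alcohol and hydrogenolysis of the α-aryloxy C–O bond if the reaction is left too long. The fallback replaces reductive cleavage by Lewis-acid debenzylation with a cation scavenger. It sets out from 6: BCl3 (4 equiv, two of which are held as borates by the two hydroxyl groups) and pentamethylbenzene (3 equiv) in CH2Cl2 at −78 °C, MeOH quench at −78 °C, then aqueous work-up. It comes back to the route directly at 7. No new intermediate is made on this way (entry F0). At −78 °C the aryl methyl ethers, the ketone and C2 are not touched.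

Step 2. The risks are nuclear bromination of the electron-rich ring, dibromination, and partial loss of the benzyl group to the HBr formed. The fallback brominates a preformed enol silane under non-acidic conditions. It sets out from 2: TMSOTf (1.2 equiv) and Et3N (1.5 equiv) in CH2Cl2 at 0 °C give 1-[4-(benzyloxy)-3,5-dimethoxyphenyl]-1-(trimethylsilyloxy)ethene F2. NBS (1.05 equiv) in THF, −78 to 0 °C, then brominates F2 at carbon only, and the sequence comes back to the route at 3.

## Further compounds

F1 | step 4 | (Z)-1-[4-(benzyloxy)-3,5-dimethoxyphenyl]-2-{2-methoxy-4-[3-(trimethylsilyloxy)propyl]phenoxy}-1-(trimethylsilyloxy)ethene | COc1cc(CCCO[Si](C)(C)C)ccc1O/C=C(\O[Si](C)(C)C)c1cc(OC)c(OCc2ccccc2)c(OC)c1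
F0 | step 5 | none | none
F2 | step 2 | 1-[4-(benzyloxy)-3,5-dimethoxyphenyl]-1-(trimethylsilyloxy)ethene | C=C(O[Si](C)(C)C)c1cc(OC)c(OCc2ccccc2)c(OC)c1
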